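The route rests on cutting the bond between C1' of the seventeen-carbon chain and C5 of the resorcinol ring. C5 is meta to both hydroxyls, so it has no nucleophilic character and Friedel–Crafts polarity fails. Both carbons are therefore used as electrophiles. In the last step a nickel-catalysed reductive cross-electrophile coupling joins unprotected 5-bromoresorcinol to the unprotected (2S,6Z,9Z)-17-chloroheptadeca-6,9-dien-2-ol, relayed through its iodide, and gives the target directly. The primary C1' radical is insulated from the C8'=C9' alkene by six methylenes. The precursor chain comes from a skipped diyne assembled from propargyl alcohol, 1-bromo-7-chloroheptane and an alkynol that takes C16' from (S)-propylene oxide.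

Key step: step 6

Remark: primed locants (C1' to C17') count the side chain outwards from the ring, and the stereocentre C16' of the target is S. The five starting materials 1, 2, 6, 7 and 13 are taken as catalogue compounds.

Step 1
Reactants: 1 propargyl alcohol (prop-2-yn-1-ol); 2 bromochloroheptane (1-bromo-7-chloroheptane)
Product: 4 chloroalkynol (10-chlorodec-2-yn-1-ol), via dilithiated propargyl alcohol 3 (not isolated)
Conditions: 1 (1.5 equiv), n-BuLi (3.0 equiv), THF/DMPU, −78 to 0 °C; then 2, 0 °C to rt; H2O
Reagents that add atoms: none
Why: Acetylide C-alkylation (SN2) should work because the carbanion of the O,C-dianion is by far the better nucleophile and bromide leaves much faster than chloride, so the chain grows only at the alkyne terminus and keeps its chloride.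

Step 2
Reactants: 4 chloroalkynol (10-chlorodec-2-yn-1-ol)
Product: 5 propargylic bromide (1-bromo-10-chlorodec-2-yne)
Conditions: CBr4, PPh3, CH2Cl2, 0 °C
Reagents that add atoms: carbon tetrabromide, BrC(Br)(Br)Br
Why: In the Appel reaction bromide displaces the alkoxyphosphonium salt of the primary propargylic alcohol under neutral conditions that leave the alkyne and the primary chloride untouched.

Step 3
Reactants: 6 silylated bromobutyne ((4-bromobut-1-yn-1-yl)trimethylsilane); 7 (S)-propylene oxide ((S)-2-methyloxirane)
Product: 10 alkynol (S)-hept-6-yn-2-ol, via Grignard reagent 8 (not isolated), via silylated alkynol 9 (not isolated)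
Conditions: 6, Mg, THF, 40 °C; CuI (10 mol %), 7, −30 to 0 °C; then MeOH, K2CO3 (cat.), rt
Reagents that add atoms: none
Why: Copper-catalysed Grignard opening of a terminal epoxide is an SN2 attack at the unsubstituted CH2 that breaks no bond at the stereocentre, so the S configuration of 7 passes unchanged into C2 of 10, and base-catalysed methanolysis then removes the alkynyl silane in the same flask.

Step 4
Reactants: 10 alkynol (S)-hept-6-yn-2-ol; 5 propargylic bromide (1-bromo-10-chlorodec-2-yne)
Product: 11 skipped diyne ((S)-17-chloroheptadeca-6,9-diyn-2-ol)
Conditions: CuI (20 mol %), Cs2CO3 (1.5 equiv), DMF, 0 °C to rt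
Reagents that add atoms: none
Why: In this copper-acetylide propargylation (skipped-diyne synthesis) the copper acetylide formed under carbonate base displaces the activated propargylic bromide, whereas the free secondary hydroxyl and the unactivated primary chloride should not react at room temperature.

Step 5
Reactants: 11 skipped diyne ((S)-17-chloroheptadeca-6,9-diyn-2-ol)
Product: 12 skipped diene ((2S,6Z,9Z)-17-chloroheptadeca-6,9-dien-2-ol)
Conditions: H2 (1 atm), Ni(OAc)2·4H2O (20 mol %), NaBH4 (20 mol %), ethylenediamine (60 mol %), EtOH, rt
Reagents that add atoms: none
Why: Syn semi-hydrogenation on amine-poisoned nickel boride (Ni2B) delivers both hydrogens to one face of each triple bond, which sets the 6Z and 9Z geometries, and the poisoned surface binds alkenes too weakly for over-reduction or for hydrogenolysis of the chloride.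

Step 6
Reactants: 12 skipped diene ((2S,6Z,9Z)-17-chloroheptadeca-6,9-dien-2-ol); 13 5-bromoresorcinol (5-bromobenzene-1,3-diol)
Product: 15 hansfordiol D (5-[(8Z,11Z,16S)-16-hydroxyheptadeca-8,11-dien-1-yl]benzene-1,3-diol), via alkyl iodide 14 (not isolated)
Conditions: 13 (1.3 equiv), NiI2 (10 mol %), 4,4'-dimethoxy-2,2'-bipyridine (10 mol %), NaI (50 mol %), pyridine (10 mol %), Zn dust (2 equiv), DMPU, 80 °C
Reagents that add atoms: none
Why: This is a nickel-catalysed reductive cross-electrophile coupling of an aryl bromide with a primary alkyl halide, a known reaction type that tolerates free hydroxyl groups: iodide slowly turns chloride 12 into iodide 14 by Finkelstein exchange, zerovalent nickel inserts into the C5–Br bond of 13, the resulting divalent arylnickel bromide captures the primary C1' radical that monovalent nickel generates from 14 by iodine-atom abstraction, reductive elimination from trivalent nickel forms the C1'–C5 bond, and Zn returns the catalyst to the zerovalent state. Two carbons of like, electrophilic polarity are thus joined, which suits C5 because it is meta to both hydroxyls and is not reached by electrophilic alkylation of the ring. No ring is closed and no stereocentre is formed, and C16' and both Z alkenes should pass unchanged because the medium holds no strong acid, strong base or heteroatom-centred radical. The step needs cross- over homo-coupling selectivity, which is secured by the two different activation modes (two-electron insertion at the sp2 bromide, halogen abstraction at the sp3 iodide) and by the slow halide relay that keeps the radical concentration low. It also needs chemoselectivity in the presence of three free hydroxyls, which is secured because no preformed organometallic nucleophile is present and, without base, the phenols are not O-alkylated. The six methylenes C2' to C7' leave the C1' radical only slow 8-exo or 9-endo cyclisations onto C8'=C9', so capture by nickel should win.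

Compound list
1 | prop-2-yn-1-ol (propargyl alcohol) | C#CCO | starting material
2 | 1-bromo-7-chloroheptane | ClCCCCCCCBr | starting material
3 | dilithiated propargyl alcohol (O,C-dianion) | [Li]C#CCO[Li] | intermediate
4 | 10-chlorodec-2-yn-1-ol | OCC#CCCCCCCCCl | intermediate
5 | 1-bromo-10-chlorodec-2-yne | BrCC#CCCCCCCCCl | intermediate
6 | (4-bromobut-1-yn-1-yl)trimethylsilane | C[Si](C)(C)C#CCCBr | starting material
7 | (S)-propylene oxide | C[C@H]1CO1 | starting material
8 | [4-(trimethylsilyl)but-3-yn-1-yl]magnesium bromide | C[Si](C)(C)C#CCC[Mg]Br | intermediate
9 | (S)-7-(trimethylsilyl)hept-6-yn-2-ol | C[C@H](O)CCCC#C[Si](C)(C)C | intermediate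
10 | (S)-hept-6-yn-2-ol | C[C@H](O)CCCC#C | intermediate
11 | (S)-17-chloroheptadeca-6,9-diyn-2-ol | C[C@H](O)CCCC#CCC#CCCCCCCCCl | intermediate
12 | (2S,6Z,9Z)-17-chloroheptadeca-6,9-dien-2-ol | C[C@H](O)CCC/C=C\C/C=C\CCCCCCCCl | intermediate
13 | 5-bromobenzene-1,3-diol (5-bromoresorcinol) | Oc1cc(O)cc(Br)c1 | starting material
14 | (2S,6Z,9Z)-17-iodoheptadeca-6,9-dien-2-ol | C[C@H](O)CCC/C=C\C/C=C\CCCCCCCI | intermediate
15 | hansfordiol D, 5-[(8Z,11Z,16S)-16-hydroxyheptadeca-8,11-dien-1-yl]benzene-1,3-diol | C[C@H](O)CCC/C=C\C/C=C\CCCCCCCc1cc(O)cc(O)c1 | target

Total step count: 6
Longest linear sequence: 5 steps (steps 1, 2, 4, 5 and 6)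

Steps most likely to fail

Step 6. Several processes may outrun the cross-coupling. Either halide may be reduced by proton or hydrogen-atom capture, either partner may homocouple, or a nickel hydride may move the skipped diene into conjugation. The fallback replaces the reductive union with a polar nucleophile–electrophile union using protected phenols. It sets out from 12 and 13 and comes back to the route at 15. Silylation of 13 (TBSCl, imidazole, DMF, rt) should give [(5-bromo-1,3-phenylene)bis(oxy)]bis(tert-butyldimethylsilane) F1. Mg in THF should turn this into 3,5-bis(tert-butyldimethylsilyloxy)phenylmagnesium bromide F2. Chloride 12 is converted separately into iodide 14, now isolated (NaI, acetone, reflux). The aryl Grignard reagent is then alkylated under copper catalysis (F2 in excess, one equivalent being spent on the free hydroxyl; Li2CuCl4 5 mol %, THF, −20 °C to rt). This should give (2S,6Z,9Z)-17-[3,5-bis(tert-butyldimethylsilyloxy)phenyl]heptadeca-6,9-dien-2-ol F3. Treatment with n-Bu4NF in THF should then release 15.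

Step 5. The diyne may be over-reduced to monoenes, incompletely reduced to enynes, or partly isomerised from Z to E on the metal surface. Any of these would give mixtures that are hard to separate. The fallback replaces catalytic hydrogenation with stoichiometric syn hydroboration and protonolysis. It sets out from 11 and comes back to the route at 12. Freshly prepared dicyclohexylborane (3.3 equiv, THF, 0 °C) should first borylate the hydroxyl and then add once, syn, to each triple bond. The expected product is (2S)-17-chloro-6,10-bis(dicyclohexylboryl)heptadeca-6,9-dien-2-yl dicyclohexylborinate F4, drawn as one regioisomer. The position of boron on each alkene is irrelevant because it is removed. Acetic acid (0 °C to 50 °C) should cleave both alkenyl carbon–boron bonds with retention, and the borinate as well, to give 12.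

Step 1. The poorly soluble dianion may alkylate sluggishly, O-alkylation may compete, or attack may occur at the chloride end. The fallback builds the same alkynol in the opposite bond order. It sets out from 2 and comes back to the route at 4. LiC≡CH·H2NCH2CH2NH2 in DMSO at rt should displace only the bromide of 2 to give 9-chloronon-1-yne F5. Deprotonation (n-BuLi, THF, −78 °C) and hydroxymethylation with paraformaldehyde should then give 4.

Further compounds
F1 | step 6 | [(5-bromo-1,3-phenylene)bis(oxy)]bis(tert-butyldimethylsilane) | CC(C)(C)[Si](C)(C)Oc1cc(Br)cc(O[Si](C)(C)C(C)(C)C)c1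
F2 | step 6 | 3,5-bis(tert-butyldimethylsilyloxy)phenylmagnesium bromide | CC(C)(C)[Si](C)(C)Oc1cc([Mg]Br)cc(O[Si](C)(C)C(C)(C)C)c1
F3 | step 6 | (2S,6Z,9Z)-17-[3,5-bis(tert-butyldimethylsilyloxy)phenyl]heptadeca-6,9-dien-2-ol | C[C@H](O)CCC/C=C\C/C=C\CCCCCCCc1cc(O[Si](C)(C)C(C)(C)C)cc(O[Si](C)(C)C(C)(C)C)c1
F4 | step 5 | (2S)-17-chloro-6,10-bis(dicyclohexylboryl)heptadeca-6,9-dien-2-yl dicyclohexylborinate (syn adduct, one regioisomer drawn) | C[C@H](OB(C1CCCCC1)C1CCCCC1)CCC/C(B(C1CCCCC1)C1CCCCC1)=C\C/C=C(B(C1CCCCC1)C1CCCCC1)\CCCCCCCCl
F5 | step 1 | 9-chloronon-1-yne | C#CCCCCCCCCl
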